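**Plan**
- Retrosynthesis: the C3'–alkenyl bond is cut first (Stille coupling of a C3' iodide with a Z-alkenylstannane). The 6'-O-methyl group and the protecting groups are then removed on paper to reach a symmetric 2',4',6'-trihydroxychalcone.
- Ring A is opened at the C1'–C2' bond to a linear methyl 9-aryl-3,5,7-trioxonon-8-enoate. Its C6–C7 bond is cut to a cinnamoyl Weinreb amide and methyl 3,5-dioxohexanoate, and the enamide C=C to 4-(methoxymethoxy)benzaldehyde.
- Enabling feature: ring A is a phloroglucinol whose oxygens on C2', C4' and C6' alternate with C1', C3' and C5', and C1' carries the cinnamoyl carbonyl carbon. This is the pattern of a 3,5,7-trioxo ester folded so that C6 meets C1.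
- Forward: the chain is joined first (Horner–Wadsworth–Emmons, then trianion acylation). Ring A, the only ring made, closes by Claisen cyclization. The symmetric ring is then differentiated by 4'-O-MOM protection, mono-O-methylation and C3' iodination, followed by deprotection and coupling.
- Stereochemistry: there are no stereocentres. The E enone comes from the Horner–Wadsworth–Emmons step. The Z side-chain alkene comes from syn-hydrozirconation and protonolysis of an alkynylstannane and is carried over with retention in the Stille coupling.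

Key step: step 4

Assumption: chalcone locants are used (ring A primed, C1' bearing the carbonyl); phosphonate 3 and methyl 3,5-dioxohexanoate 5 are taken as purchasable reagents.

**Step 1**
Reactants: 1 4-hydroxybenzaldehyde
Product: 2 4-(methoxymethoxy)benzaldehyde
Conditions: MOMCl, iPr2NEt, CH2Cl2, 0 °C → rt
Reagents that add atoms: chloromethyl methyl ether, COCCl
Why: Williamson-type O-alkylation of the phenol with an α-chloro ether should give the MOM ether, which is stable to every basic step up to step 7.

**Step 2**
Reactants: 2 4-(methoxymethoxy)benzaldehyde; 3 diethyl {2-[methoxy(methyl)amino]-2-oxoethyl}phosphonate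
Product: 4 (E)-N-methoxy-3-[4-(methoxymethoxy)phenyl]-N-methylprop-2-enamide
Conditions: NaH, THF, 0 °C → rt
Reagents that add atoms: none
Why: Horner–Wadsworth–Emmons olefination of an aromatic aldehyde with a stabilised amide phosphonate should give the E enamide under thermodynamic control, which fixes the enone geometry of the target.

**Step 3**
Reactants: 4 (E)-N-methoxy-3-[4-(methoxymethoxy)phenyl]-N-methylprop-2-enamide; 5 methyl 3,5-dioxohexanoate
Product: 7 methyl (E)-9-[4-(methoxymethoxy)phenyl]-3,5,7-trioxonon-8-enoate, via trilithium trienolate of methyl 3,5-dioxohexanoate 6 (not isolated)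
Conditions: 5, LiN(iPr)2 (3.2 equiv), THF, −78 → 0 °C; then 4, −78 → −20 °C; AcOH, then pH 5 buffer
Reagents that add atoms: none
Why: Acylation of a β,δ-diketo ester trianion at its terminal, most basic carbon by a Weinreb amide should add 1,2 and hold the product as a chelated tetrahedral adduct until the quench, so that neither double addition nor proton transfer from the more acidic triketo ester can occur.

**Step 4**
Reactants: 7 methyl (E)-9-[4-(methoxymethoxy)phenyl]-3,5,7-trioxonon-8-enoate
Product: 9 (E)-3-[4-(methoxymethoxy)phenyl]-1-(2,4,6-trihydroxyphenyl)prop-2-en-1-one, via 2-{(E)-3-[4-(methoxymethoxy)phenyl]acryloyl}cyclohexane-1,3,5-trione 8 (not isolated)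
Conditions: KOH (excess), MeOH, 0 °C → rt, Ar; then ice-cold dilute HCl to pH 4
Reagents that add atoms: none
Why: Excess KOH in methanol converts 7 into its polyenolate, and the carbanion at C6, flanked by the C5 and C7 carbonyls, adds to the ester carbonyl C1 and expels methoxide, an intramolecular Claisen (Dieckmann-type) acylation that forms the C1'–C2' bond. Ring A, the only ring made, closes in the 6-exo-trig mode, and trione 8 enolises at once to the aromatic phloroglucinol, which makes the closure irreversible. The closest known reaction type is the base-induced Claisen cyclization of 3,5,7-triketo esters to acylphloroglucinols, the laboratory counterpart of the chalcone synthase folding. No stereocentre is formed and the E enone is not touched. The step needs chemoselectivity for the C6-to-C1 Claisen closure over the C2-to-C7 aldol closure and over lactonisation to a 4-hydroxy-2-pyrone; the intact methyl ester under strongly basic, non-buffered conditions keeps C1 an acyl donor, the C7 carbonyl is a poor aldol acceptor because it is enolised and conjugated to the 4-alkoxystyryl group, and any pyrone is reopened by methoxide. Acidifying cold and quickly should deliver the open chalcone 9 and not its flavanone.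

**Step 5**
Reactants: 9 (E)-3-[4-(methoxymethoxy)phenyl]-1-(2,4,6-trihydroxyphenyl)prop-2-en-1-one
Product: 10 (E)-1-[2,6-dihydroxy-4-(methoxymethoxy)phenyl]-3-[4-(methoxymethoxy)phenyl]prop-2-en-1-one
Conditions: MOMCl (1.05 equiv), iPr2NEt, THF, 0 °C
Reagents that add atoms: chloromethyl methyl ether, COCCl
Why: Selective O-alkylation should occur at the 4'-hydroxyl, which is para to the carbonyl, the most acidic and the only one not tied up in the hydrogen bond to the ketone, and the symmetry of 9 makes the two remaining ortho hydroxyls equivalent.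

**Step 6**
Reactants: 10 (E)-1-[2,6-dihydroxy-4-(methoxymethoxy)phenyl]-3-[4-(methoxymethoxy)phenyl]prop-2-en-1-one
Product: 11 (E)-1-[2-hydroxy-6-methoxy-4-(methoxymethoxy)phenyl]-3-[4-(methoxymethoxy)phenyl]prop-2-en-1-one
Conditions: Me2SO4 (1.1 equiv), K2CO3, acetone, 40 °C
Reagents that add atoms: dimethyl sulfate, COS(=O)(=O)OC
Why: Williamson O-methylation of one of the two equivalent ortho hydroxyls should stop after one methyl group because the remaining hydroxyl is locked in a strong chelate with the ketone, and any flavanone tautomer of 10 is reopened by E1cB elimination under these conditions and funnelled to the same chalcone.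

**Step 7**
Reactants: 11 (E)-1-[2-hydroxy-6-methoxy-4-(methoxymethoxy)phenyl]-3-[4-(methoxymethoxy)phenyl]prop-2-en-1-one
Product: 12 (E)-1-[2-hydroxy-3-iodo-6-methoxy-4-(methoxymethoxy)phenyl]-3-[4-(methoxymethoxy)phenyl]prop-2-en-1-one
Conditions: BnMe3N·ICl2 (1.05 equiv), NaHCO3, CH2Cl2–MeOH, rt, dark
Reagents that add atoms: benzyltrimethylammonium dichloroiodate, C[N+](C)(C)Cc1ccccc1.Cl[I-]Cl
Why: Electrophilic aromatic iodination of an ortho-hydroxyaryl ketone should take place at C3', ortho to the free hydroxyl and para to the methoxy group, as is usual for 2-hydroxy-4,6-dialkoxyaryl ketones, while the bicarbonate buffer protects the MOM ethers and the electron-poor enone and ring B stay untouched.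

**Step 8**
Reactants: 12 (E)-1-[2-hydroxy-3-iodo-6-methoxy-4-(methoxymethoxy)phenyl]-3-[4-(methoxymethoxy)phenyl]prop-2-en-1-one
Product: 13 (E)-1-(2,4-dihydroxy-3-iodo-6-methoxyphenyl)-3-(4-hydroxyphenyl)prop-2-en-1-one
Conditions: HCl (3 M aq.), MeOH, rt
Reagents that add atoms: none
Why: Acid-catalysed acetal exchange with methanol should remove both MOM groups at room temperature without closing the flavanone, and it is placed before the side chain is introduced because the Z-hydroxyalkenyl phenol of the target would cyclise to a chromene in acid.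

**Step 9**
Reactants: 14 2-methylbut-3-yn-2-ol
Product: 15 2-methyl-4-(tributylstannyl)but-3-yn-2-ol
Conditions: n-BuLi (2.05 equiv), THF, −78 → 0 °C; Bu3SnCl (1.0 equiv), −78 °C → rt; aq. NH4Cl
Reagents that add atoms: tributyltin chloride, CCCC[Sn](Cl)(CCCC)CCCC
Why: Stannylation of the alkoxide–acetylide dianion should take place at the acetylide carbon, the more nucleophilic site towards tin, and any O–Sn bond is hydrolysed on work-up.

**Step 10**
Reactants: 15 2-methyl-4-(tributylstannyl)but-3-yn-2-ol
Product: 17 (Z)-2-methyl-4-(tributylstannyl)but-3-en-2-ol, via geminal stannyl zirconocenyl alkene 16 (not isolated)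
Conditions: Cp2Zr(H)Cl (2.2 equiv), THF, rt; then H2O
Reagents that add atoms: none
Why: After the first equivalent has metalated the hydroxyl, syn-hydrozirconation of the alkynylstannane should place zirconium on the tin-bearing carbon and hydrogen on C3, and protonolysis of the C–Zr bond with retention leaves tin cis to the carbinol carbon, which sets the Z geometry.

**Step 11**
Reactants: 13 (E)-1-(2,4-dihydroxy-3-iodo-6-methoxyphenyl)-3-(4-hydroxyphenyl)prop-2-en-1-one; 17 (Z)-2-methyl-4-(tributylstannyl)but-3-en-2-ol
Product: 18 (E)-1-{2,4-dihydroxy-3-[(Z)-3-hydroxy-3-methylbut-1-enyl]-6-methoxyphenyl}-3-(4-hydroxyphenyl)prop-2-en-1-one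
Conditions: Pd2(dba)3 (cat.), AsPh3, CuI (cat.), DMF (degassed), 45 °C, dark; aq. KF work-up, neutral chromatography
Reagents that add atoms: none
Why: Stille coupling (oxidative addition of zerovalent palladium into the aryl C–I bond, CuI-assisted transfer of the alkenyl group with retention, reductive elimination) should join C3' to the Z-alkenyl unit under neutral conditions, which tolerate the free phenols and tertiary alcohol and avoid both the base-induced flavanone closure and the acid-induced chromene closure of the product.

**Compound list**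
1 | 4-hydroxybenzaldehyde | O=Cc1ccc(O)cc1 | starting material
2 | 4-(methoxymethoxy)benzaldehyde | COCOc1ccc(C=O)cc1 | intermediate
3 | diethyl {2-[methoxy(methyl)amino]-2-oxoethyl}phosphonate | CCOP(=O)(CC(=O)N(C)OC)OCC | starting material
4 | (E)-N-methoxy-3-[4-(methoxymethoxy)phenyl]-N-methylprop-2-enamide | COCOc1ccc(/C=C/C(=O)N(C)OC)cc1 | intermediate
5 | methyl 3,5-dioxohexanoate | COC(=O)CC(=O)CC(C)=O | starting material
6 | trilithium trienolate of methyl 3,5-dioxohexanoate | [Li+].[Li+].[Li+].C=C([O-])C=C([O-])C=C([O-])OC | intermediate (not isolated)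
7 | methyl (E)-9-[4-(methoxymethoxy)phenyl]-3,5,7-trioxonon-8-enoate (drawn as the triketo tautomer) | COCOc1ccc(/C=C/C(=O)CC(=O)CC(=O)CC(=O)OC)cc1 | intermediate
8 | 2-{(E)-3-[4-(methoxymethoxy)phenyl]acryloyl}cyclohexane-1,3,5-trione | COCOc1ccc(/C=C/C(=O)C2C(=O)CC(=O)CC2=O)cc1 | intermediate (not isolated)
9 | (E)-3-[4-(methoxymethoxy)phenyl]-1-(2,4,6-trihydroxyphenyl)prop-2-en-1-one | COCOc1ccc(/C=C/C(=O)c2c(O)cc(O)cc2O)cc1 | intermediate
10 | (E)-1-[2,6-dihydroxy-4-(methoxymethoxy)phenyl]-3-[4-(methoxymethoxy)phenyl]prop-2-en-1-one | COCOc1ccc(/C=C/C(=O)c2c(O)cc(OCOC)cc2O)cc1 | intermediate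
11 | (E)-1-[2-hydroxy-6-methoxy-4-(methoxymethoxy)phenyl]-3-[4-(methoxymethoxy)phenyl]prop-2-en-1-one | COCOc1ccc(/C=C/C(=O)c2c(O)cc(OCOC)cc2OC)cc1 | intermediate
12 | (E)-1-[2-hydroxy-3-iodo-6-methoxy-4-(methoxymethoxy)phenyl]-3-[4-(methoxymethoxy)phenyl]prop-2-en-1-one | COCOc1ccc(/C=C/C(=O)c2c(O)c(I)c(OCOC)cc2OC)cc1 | intermediate
13 | (E)-1-(2,4-dihydroxy-3-iodo-6-methoxyphenyl)-3-(4-hydroxyphenyl)prop-2-en-1-one | COc1cc(O)c(I)c(O)c1C(=O)/C=C/c1ccc(O)cc1 | intermediate
14 | 2-methylbut-3-yn-2-ol | CC(C)(O)C#C | starting material
15 | 2-methyl-4-(tributylstannyl)but-3-yn-2-ol | CCCC[Sn](CCCC)(CCCC)C#CC(C)(C)O | intermediate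
16 | zirconocene chloride alkoxide of 4-[chlorobis(cyclopentadienyl)zirconio]-2-methyl-4-(tributylstannyl)but-3-en-2-ol, tin cis and zirconium trans to the carbinol carbon | CC(C)(O[Zr](Cl)(C1C=CC=C1)C1C=CC=C1)/C=C(/[Zr](Cl)(C1C=CC=C1)C1C=CC=C1)[Sn](CCCC)(CCCC)CCCC | intermediate (not isolated)
17 | (Z)-2-methyl-4-(tributylstannyl)but-3-en-2-ol | CC(C)(O)/C=C\[Sn](CCCC)(CCCC)CCCC | intermediate
18 | (E)-1-{2,4-dihydroxy-3-[(Z)-3-hydroxy-3-methylbut-1-enyl]-6-methoxyphenyl}-3-(4-hydroxyphenyl)prop-2-en-1-one | COc1cc(O)c(/C=C\C(C)(C)O)c(O)c1C(=O)/C=C/c1ccc(O)cc1 | target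

**Count**
Total steps: 11. Longest linear sequence: 9 steps (steps 1–8, then step 11); the stannane branch is 2 steps (steps 9–10).

**Steps most likely to fail**

Step 4. The polyenolate may close instead by aldol attack of C2 on C7, lactonise through an enol oxygen to a 4-hydroxy-2-pyrone, or lose the ester by hydrolysis before cyclising. The freed chalcone may also ring-close to the flavanone during acidification. Fallback: ring A is bought and not built. The fallback sets out from aldehyde 2 and comes back to the route at chalcone 11. Commercial 1-(2,4-dihydroxy-6-methoxyphenyl)ethanone is protected at its non-chelated 4-hydroxyl (MOMCl, iPr2NEt, CH2Cl2) to give 1-[2-hydroxy-6-methoxy-4-(methoxymethoxy)phenyl]ethanone F1. Claisen–Schmidt condensation of this ketone with 2 (KOH, EtOH–H2O, rt) should give 11 directly, and the route continues at step 7.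

Step 11. Oxidative addition and transmetalation at an iodide flanked by two hydroxyls may be slow. That would leave time for protodestannylation of 17 by the acidic phenols, Z-to-E isomerisation of the alkenyl group, or reductive loss of iodine. Fallback: a Suzuki–Miyaura coupling with a silyl-protected Z-alkenylboronate. It sets out from iodide 13 and alkyne 14 and comes back at target 18. Alkyne 14 is silylated (TESOTf, 2,6-lutidine, CH2Cl2) to triethyl[(2-methylbut-3-yn-2-yl)oxy]silane F2. Rhodium-catalysed trans-hydroboration ([Rh(cod)Cl]2, P(iPr)3, Et3N, pinacolborane, cyclohexane, rt) should give triethyl{[(Z)-2-methyl-4-(4,4,5,5-tetramethyl-1,3,2-dioxaborolan-2-yl)but-3-en-2-yl]oxy}silane F3. Coupling with 13 (Pd(OAc)2, SPhos, K3PO4, THF–H2O, 40 °C, cold buffered work-up) should give (E)-1-{2,4-dihydroxy-6-methoxy-3-[(Z)-3-methyl-3-(triethylsilyloxy)but-1-enyl]phenyl}-3-(4-hydroxyphenyl)prop-2-en-1-one F4. Buffered fluoride (TBAF, AcOH, THF, 0 °C) then frees the tertiary alcohol to give 18.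

Step 3. Trianion formation may be incomplete, the trianion may be quenched by proton transfer, 5 may self-condense, or the triketo ester may cyclise during work-up and isolation. Fallback: the chain is built in the other order. It sets out from Weinreb amide 4 and comes back at triketo ester 7. The dianion of pentane-2,4-dione (LiN(iPr)2, 2 equiv, THF) is acylated at its terminal carbon by 4 to give (E)-8-[4-(methoxymethoxy)phenyl]oct-7-ene-2,4,6-trione F5. The trianion of this triketone (LiN(iPr)2, excess, THF) is then carboxylated at the terminal methyl group with dimethyl carbonate to give 7.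

**Further compounds**
F1 | step 4 | 1-[2-hydroxy-6-methoxy-4-(methoxymethoxy)phenyl]ethanone | CC(=O)c1c(O)cc(OCOC)cc1OC
F2 | step 11 | triethyl[(2-methylbut-3-yn-2-yl)oxy]silane | CC[Si](CC)(CC)OC(C)(C)C#C
F3 | step 11 | triethyl{[(Z)-2-methyl-4-(4,4,5,5-tetramethyl-1,3,2-dioxaborolan-2-yl)but-3-en-2-yl]oxy}silane | CC[Si](CC)(CC)OC(C)(C)/C=C\B1OC(C)(C)C(C)(C)O1
F4 | step 11 | (E)-1-{2,4-dihydroxy-6-methoxy-3-[(Z)-3-methyl-3-(triethylsilyloxy)but-1-enyl]phenyl}-3-(4-hydroxyphenyl)prop-2-en-1-one | COc1cc(O)c(/C=C\C(C)(C)O[Si](CC)(CC)CC)c(O)c1C(=O)/C=C/c1ccc(O)cc1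
F5 | step 3 | (E)-8-[4-(methoxymethoxy)phenyl]oct-7-ene-2,4,6-trione | COCOc1ccc(/C=C/C(=O)CC(=O)CC(C)=O)cc1
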